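## The problem

Target **16** is a 1',3-linked bis-indole: C3 of a 4,5,6-tribromo-2-(methylthio)-1H-indole (unit A, unprimed atoms, pyrrole ring = ring A) carries N1' of a 2',4',6'-tribromo-3'-(methylthio)indole (unit B, primed atoms, pyrrole ring = ring B). The N1'–C3 bond lies between C2–SMe and the peri C4–Br on one side and C2'–Br and C7'–H on the other, and the molecule holds six aryl C–Br bonds. A late transition-metal N-arylation would therefore be hindered and unselective, so the bond is better made early as an ordinary N–alkyl bond with both rings grown around it. There is no stereogenic centre, so nothing has to be set and nothing can serve as a control element; the only stereochemical element is the crowded N1'–C3 axis. Every bromine has a fixed address, and bromination of a finished bis-indole could not tell C5', C7' and C7 from the wanted carbons, so the halogen patterns must arrive with the benzene rings. Once in place, the C–Br bonds (above all the C2'–Br of a 2-haloindole), the two thioethers and the free N1–H exclude organolithium reagents, catalytic hydrogenation, reductive desulfurization and strong oxidants. In ring B, the sulfur on C3', the C3'–C3a' bond and the 4',6'-dibromo pattern are exactly what ortho-alkylation of symmetric 3,5-dibromoaniline by the sulfur ylide of a (methylthio)acetate leaves behind. Sulfur stays on C3', the ester becomes a C2' lactam carbonyl, and that carbonyl is the precursor of C2'–Br. The 4,5,6-tribromo pattern of unit A maps likewise onto a symmetric 3,4,5-tribromoaryl hydrazine, so neither ring closure faces a regiochemical choice.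

## Retrosynthesis

**C2–S (16 ⇒ 15).** The thioether on C2 of unit A is removed first. In **15** the pyrrole ring of unit B is fully substituted and every benzo position is deactivated, so C2 of unit A, with C3 blocked, is the one site open to an electrophilic sulfur reagent. Carrying this sulfur through the ring-A closure would need a thio-substituted carbonyl partner for which no dependable indolization exists. The forward step must sulfenylate a deactivated 3-substituted indole at C2.

**Ring A (15 ⇒ 10 + 13).** C3–C3a and N1–C2 are cut in a Fischer sense, through hydrazone **14**. This leaves the N1'–C3 bond untouched: it becomes the N–CH2 bond of aldehyde **10**, so the hindered N-heteroaryl linkage is never made by coupling. Hydrazine **13** is symmetric, so the sigmatropic shift can give only the 4,5,6-tribromo pattern. It comes from aniline **11** through diazonium salt **12**. The forward step asks an electron-poor aryl hydrazone to rearrange under acid that spares C2'–Br and the thioether.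

**Functional-group changes (10 ⇒ 9 ⇒ 8).** The aldehyde is traced to the ethyl ester of **9** by partial hydride reduction, and C2'–Br with the aromatic ring B is traced to the lactam carbonyl of oxindole **8** by dehydrative bromination. Aromatizing before the reduction and the Fischer step removes the acidic C3'–H and the lactam carbonyl, which would interfere with hydride, hydrazine and acid.

**Ring B (8 ⇒ 3 + 4), the key cut.** C3'–C3a' and N1'–C2' are cut, going back to glycinate **3** and sulfide **4** through N-chloro amine **5**, azasulfonium salt **6** and amino diester **7**. A Friedel–Crafts closure onto a ring carrying two bromines would be slow, and a metal-catalysed closure is excluded by the bromides. The sigmatropic route needs no nucleophilic ring and leaves sulfur on C3'. The bicyclic core reduces to an achiral aniline and a simple ester. The forward step needs ortho delivery only, which the symmetry of the aryl ring makes unambiguous.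

**N–CH2 (3 ⇒ 1 + 2).** The glycinate is cut at nitrogen to aniline **1** and bromo ester **2**. This early SN2 step fixes the future N1'–C3 bond and supplies the two carbons that become C3 and C2 of unit A.

## Roads not taken

**Alternative 1:** Here N1'–C2' and N1'–C7a' are cut, so ring B is assembled on the amino nitrogen of a finished unit A. The 3-aminoindole A1 would condense with the α-sulfenyl arylacetaldehyde A2 to an enamine, whose nitrogen displaces the fluoride activated by the para nitro group, giving A3. Nitro reduction, amine-directed bromination at C4' and C6' plus bromination at C2', and reductive removal of the amino group through its diazonium salt would follow.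
- Merits: it is more convergent than the chosen plan, both thioethers are in place before the union, and it needs neither a Fischer step on an electron-poor hydrazine nor a late sulfenylation. In these respects it is the better road.
- Weak points: A1 is an oxidation-prone 3-aminoindole and A2 an enolizable aldehyde, each needing several steps. After A3 about four more operations are required, among them a triple bromination in the presence of two thioethers, the free C7 and N1–H, and a diazotization on an indole-rich substrate.
- Comparison: the ring-B bromine pattern would be written late by electrophilic substitution, not bought with the aniline. The chosen plan has no bromination step and no nitro/amino detour, at the cost of a linear sequence.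

**Alternative 2:** Only N1'–C2' is cut. Base would turn the gem-dibromovinyl group of diarylamine A4 into a bromoalkyne, and the amine nitrogen would add to its bromine-bearing carbon, giving A5 with C2'–Br formed during ring closure.
- Merits: no lactam-to-bromide exchange is needed, the cyclization of ortho-(dibromovinyl)anilines to 2-bromoindoles is known, and the later C3' sulfenylation of a free indole 3-position is about the most reliable indole reaction. Here this road is stronger.
- Weak points: the nucleophile is a hindered, weakly nucleophilic diarylamine. A4 itself needs a C–N bond between an indole 3-position and a doubly deactivated ortho-substituted aniline, plus a Ramirez olefination. The N-acetyl group must survive the base. Two sulfenylations (C3', then C2 after deacylation) remain.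
- Comparison: the chosen plan puts the C3' sulfur in during ring formation and needs one late sulfenylation, not two. Its starting materials are two anilines and two esters.

**Alternative 3:** The strategic cut is C3–C3a and N1–C2 of ring A. Ring B would be taken from the preformed indole A6 by C3' sulfenylation, C2' bromination and N-alkylation with a protected bromoacetaldehyde. Condensation with **13** gives hydrazone A7, identical with **14**, and acid gives A8, identical with **15**.
- Merits: every operation on ring B is routine indole substitution, with no lactam-to-bromide exchange and no partial ester reduction. If A6 can be bought the count is equal or one step shorter, and in that case this road is at least as good.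
- Weak points: the Fischer step is shared by both plans, so the main risk is not reduced. If A6 has to be made, three or four steps are added and the ring-B pattern must be built anyway.
- Comparison: the chosen plan makes ring B from 3,5-dibromoaniline with the pattern fixed by symmetry, installs the C3' sulfur and the N-tether during the ring-forming sequence, and does not depend on A6.

Key step: step 2

Assumption: the target is drawn without a descriptor for the N1'–C3 axis, so it is treated as the racemate (or as a freely rotating axis) and no atroposelective step is planned.

## Route

Step 1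
Reactants: 1 3,5-dibromoaniline; 2 ethyl bromoacetate
Product: 3 ethyl N-(3,5-dibromophenyl)glycinate
Conditions: NaOAc, NaI (cat.), EtOH, 80 °C
Reagents that add atoms: none
Why: SN2 N-alkylation of a weakly basic aniline by an α-halo ester; the product is a still weaker nucleophile, which should hold the reaction at monoalkylation, and NaOAc takes up the HBr.

Step 2
Reactants: 3 ethyl N-(3,5-dibromophenyl)glycinate; 4 ethyl (methylthio)acetate
Product: 8 ethyl 2-[4,6-dibromo-3-(methylthio)-2-oxoindolin-1-yl]acetate (racemic), via N-chloro glycinate 5 (not isolated), via azasulfonium chloride 6 (not isolated), via amino diester 7 (not isolated)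
Conditions: tBuOCl, CH2Cl2, −70 °C; then 4, −70 °C; then Et3N, −70 °C to rt; then 2 M aq. HCl, Et2O, rt
Reagents that add atoms: none
Why: tBuOCl chlorinates the nitrogen of 3 to give 5, and the sulfur of 4 displaces chloride from nitrogen to give azasulfonium salt 6. Et3N removes a proton from the ester-activated S–CH2 group, and the ylide undergoes a [2,3]-sigmatropic shift (Sommelet–Hauser type) across S–N–C(ipso)–C(ortho), forming C3'–C3a' and breaking S–N; a proton shift then restores the arene as 7. Acid lets the anilinic nitrogen attack the new ester, closing N1'–C2' in a 5-exo-trig lactamization with loss of ethanol to give 8. The closest known reaction type is the Gassman oxindole synthesis, which is established for N-alkyl and for electron-poor anilines. Ortho delivery is inherent in the five-centre transition state, and the two ortho carbons of the 3,5-dibromoaryl ring are equivalent, so only the 4',6'-dibromo oxindole can form; the concerted shift does not depend on ring nucleophilicity. The ylide should form at CH2CO2Et and not at S–CH3 because of the ester. The sulfide is added cold before any base so that 5 does not lose HCl to the glyoxylate imine. The C3' stereocentre of 8 is formed without control and is erased in step 3.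

Step 3
Reactants: 8 ethyl 2-[4,6-dibromo-3-(methylthio)-2-oxoindolin-1-yl]acetate
Product: 9 ethyl 2-[2,4,6-tribromo-3-(methylthio)indol-1-yl]acetate
Conditions: POBr3, ClCH2CH2Cl, 80 °C; then ice-water
Reagents that add atoms: phosphorus oxybromide (POBr3), O=P(Br)(Br)Br
Why: Dehydrative bromination of an oxindole: the lactam oxygen is activated on phosphorus (Vilsmeier-type), bromide adds at C2', and loss of the phosphate and the acidic C3'–H aromatizes ring B to the 2-bromoindole; the ester, thioether and aryl bromides should be untouched.

Step 4
Reactants: 9 ethyl 2-[2,4,6-tribromo-3-(methylthio)indol-1-yl]acetate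
Product: 10 2-[2,4,6-tribromo-3-(methylthio)indol-1-yl]acetaldehyde
Conditions: iBu2AlH (1.1 equiv), CH2Cl2, −78 °C; then MeOH, aq. KNaC4H4O6
Reagents that add atoms: none
Why: Partial reduction of an ester through the aluminium hemiacetal, which is stable at −78 °C; C–Br bonds, including C2'–Br, are inert to iBu2AlH at this temperature, and the aldehyde is used promptly.

Step 5
Reactants: 11 3,4,5-tribromoaniline
Product: 13 (3,4,5-tribromophenyl)hydrazine, via diazonium chloride 12 (not isolated)
Conditions: NaNO2, conc. HCl–AcOH, 0 °C; then SnCl2·2H2O, conc. HCl, 0 °C to rt; then aq. NaOH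
Reagents that add atoms: sodium nitrite (NaNO2), [Na+].[O-]N=O
Why: Diazotization of a weakly basic aniline in strong acid, then reduction of the diazonium ion by divalent tin to the aryl hydrazine, the standard route to aryl hydrazines; SnCl2 does not touch aryl bromides.

Step 6
Reactants: 10 2-[2,4,6-tribromo-3-(methylthio)indol-1-yl]acetaldehyde; 13 (3,4,5-tribromophenyl)hydrazine
Product: 15 4,5,6-tribromo-3-[2,4,6-tribromo-3-(methylthio)indol-1-yl]-1H-indole, via hydrazone 14 (not isolated)
Conditions: EtOH, AcOH (cat.), rt; then ZnCl2, AcOH, 100 °C
Reagents that add atoms: none
Why: Fischer indole synthesis: 14 tautomerizes to the ene-hydrazine, the [3,3] shift forms C3–C3a at either of two equivalent ortho carbons, and the resulting aminal closes N1–C2 and loses ammonia; aldehyde hydrazones and 3,5-dihaloaryl hydrazines are established substrates, and the symmetric aryl group allows only the 4,5,6-tribromo pattern.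

Step 7
Reactants: 15 4,5,6-tribromo-3-[2,4,6-tribromo-3-(methylthio)indol-1-yl]-1H-indole
Product: 16 4,5,6-tribromo-2-(methylthio)-3-[2,4,6-tribromo-3-(methylthio)indol-1-yl]-1H-indole
Conditions: MeSSMe, SO2Cl2, CH2Cl2, −20 °C (gives MeSCl); then 15, CH2Cl2, 0 °C to rt
Reagents that add atoms: methanesulfenyl chloride, CSCl (made in the flask from dimethyl disulfide, CSSC, and sulfuryl chloride, O=S(=O)(Cl)Cl)
Why: Electrophilic sulfenylation of a 3-substituted indole at C2 by a sulfenyl chloride, either directly or by attack at C3 followed by a 1,2-shift of sulfur; unit B has no free pyrrole position and its benzo CH positions are deactivated, so only C2 of unit A should react.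

## Compound list

1 | 3,5-dibromoaniline | Nc1cc(Br)cc(Br)c1 | starting material
2 | ethyl bromoacetate | CCOC(=O)CBr | starting material
3 | ethyl N-(3,5-dibromophenyl)glycinate | CCOC(=O)CNc1cc(Br)cc(Br)c1 | intermediate
4 | ethyl (methylthio)acetate | CCOC(=O)CSC | starting material
5 | ethyl N-chloro-N-(3,5-dibromophenyl)glycinate (not isolated) | CCOC(=O)CN(Cl)c1cc(Br)cc(Br)c1 | intermediate
6 | [N-(3,5-dibromophenyl)-N-(2-ethoxy-2-oxoethyl)amino](2-ethoxy-2-oxoethyl)methylsulfonium chloride (racemic at sulfur; not isolated) | CCOC(=O)CN(c1cc(Br)cc(Br)c1)[S+](C)CC(=O)OCC.[Cl-] | intermediate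
7 | ethyl 2-[2,4-dibromo-6-[(2-ethoxy-2-oxoethyl)amino]phenyl]-2-(methylthio)acetate (racemic; not isolated) | CCOC(=O)CNc1cc(Br)cc(Br)c1C(SC)C(=O)OCC | intermediate
8 | ethyl 2-[4,6-dibromo-3-(methylthio)-2-oxoindolin-1-yl]acetate (racemic) | CCOC(=O)CN1C(=O)C(SC)c2c(Br)cc(Br)cc21 | intermediate
9 | ethyl 2-[2,4,6-tribromo-3-(methylthio)indol-1-yl]acetate | CCOC(=O)Cn1c(Br)c(SC)c2c(Br)cc(Br)cc21 | intermediate
10 | 2-[2,4,6-tribromo-3-(methylthio)indol-1-yl]acetaldehyde | O=CCn1c(Br)c(SC)c2c(Br)cc(Br)cc21 | intermediate
11 | 3,4,5-tribromoaniline | Nc1cc(Br)c(Br)c(Br)c1 | starting material
12 | 3,4,5-tribromobenzenediazonium chloride (not isolated) | N#[N+]c1cc(Br)c(Br)c(Br)c1.[Cl-] | intermediate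
13 | (3,4,5-tribromophenyl)hydrazine | NNc1cc(Br)c(Br)c(Br)c1 | intermediate
14 | 2-[2,4,6-tribromo-3-(methylthio)indol-1-yl]acetaldehyde (3,4,5-tribromophenyl)hydrazone (E drawn, geometry of no consequence; not isolated) | CSc1c(Br)n(C/C=N/Nc2cc(Br)c(Br)c(Br)c2)c2cc(Br)cc(Br)c12 | intermediate
15 | 4,5,6-tribromo-3-[2,4,6-tribromo-3-(methylthio)indol-1-yl]-1H-indole | CSc1c(Br)n(-c2c[nH]c3cc(Br)c(Br)c(Br)c23)c2cc(Br)cc(Br)c12 | intermediate
16 | 4,5,6-tribromo-2-(methylthio)-3-[2,4,6-tribromo-3-(methylthio)indol-1-yl]-1H-indole | CSc1[nH]c2cc(Br)c(Br)c(Br)c2c1-n1c(Br)c(SC)c2c(Br)cc(Br)cc21 | target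

## Step count and risks

Total: 7 steps. Longest linear sequence: 6 steps (1 → 3 → 8 → 9 → 10 → 15 → 16); the hydrazine branch (11 → 13) adds one step and joins at step 6.

**Step 2 (key step).** The N–CH2 hydrogens of the glycinate are activated by the ester. The most likely failure is loss of HCl from the N-chloro amine, or base-induced fragmentation of the azasulfonium salt, to the N-aryl imine of ethyl glyoxylate before the ylide rearranges. A second weakness is slow lactamization by a hindered, weakly nucleophilic nitrogen. The fallback removes the activated hydrogens by running the same ylide rearrangement on the primary aniline. It sets out from 1 and 4: tBuOCl, then 4, Et3N and acid should give 4,6-dibromo-3-(methylthio)indolin-2-one F1. POBr3 in hot ClCH2CH2Cl should turn F1 into 2,4,6-tribromo-3-(methylthio)-1H-indole F2. N-alkylation of F2 with 2 (NaH, DMF, 0 °C) rejoins the route at 9.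

**Step 6.** A nitrogen substituent on the carbon that becomes C3 can favour heterolytic N–N cleavage of the protonated ene-hydrazine over the [3,3] shift. The shift onto an electron-poor ring is also slow, and long exposure to hot acid invites hydrolysis at C2'–Br. The fallback closes ring A by a different bond-forming logic. It sets out from 11, which is iodinated at one of its two equivalent free ortho positions (ICl, AcOH) to give 3,4,5-tribromo-2-iodoaniline F3. F3 is condensed with 10 and cyclized with Pd(OAc)2, DABCO, DMF, 85 °C: enamine formation, oxidative addition of zerovalent palladium to the C–I bond, and intramolecular Heck-type closure of C3–C3a. This returns to the route at 15. It relies on the C–I bond reacting well before any C–Br bond.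

**Step 7.** Electrophilic attack on a tribrominated, sterically shielded indole may be too slow, leaving N-sulfenylation or decomposition of the sulfenyl chloride as the main events. The fallback brings in the C2 sulfur through a thiolactam. It sets out from 15, which is oxidized at C2 (DMSO, conc. HCl, AcOH) to 4,5,6-tribromo-3-[2,4,6-tribromo-3-(methylthio)indol-1-yl]indolin-2-one F4. Lawesson's reagent in toluene at 80 °C should convert F4 into 4,5,6-tribromo-3-[2,4,6-tribromo-3-(methylthio)indol-1-yl]indoline-2-thione F5. S-methylation of F5 (MeI, K2CO3, acetone) gives 16 directly.

**Step 3.** The exchange of the lactam oxygen for bromine may stall at the enol phosphate stage, or the side-chain ester carbonyl may take part in the activated iminium ion. The fallback avoids the exchange and bypasses step 4 as well. It sets out from 8: excess iBu2AlH (CH2Cl2, −78 to 0 °C, acidic work-up) should reduce both the ester and the lactam, the hemiaminal dehydrating to the indole, to give 2-[4,6-dibromo-3-(methylthio)indol-1-yl]ethanol F6. NBS in CH2Cl2 at 0 °C brominates the free C2' position to give 2-[2,4,6-tribromo-3-(methylthio)indol-1-yl]ethanol F7. Parikh–Doering oxidation of F7 (SO3·pyridine, DMSO, iPr2NEt), chosen because it spares the thioether, returns to the route at 10.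

## Further compounds

F1 | step 2 | 4,6-dibromo-3-(methylthio)indolin-2-one (racemic) | CSC1C(=O)Nc2cc(Br)cc(Br)c21
F2 | step 2 | 2,4,6-tribromo-3-(methylthio)-1H-indole | CSc1c(Br)[nH]c2cc(Br)cc(Br)c12
F3 | step 6 | 3,4,5-tribromo-2-iodoaniline | Nc1cc(Br)c(Br)c(Br)c1I
F4 | step 7 | 4,5,6-tribromo-3-[2,4,6-tribromo-3-(methylthio)indol-1-yl]indolin-2-one (racemic) | CSc1c(Br)n(C2C(=O)Nc3cc(Br)c(Br)c(Br)c32)c2cc(Br)cc(Br)c12
F5 | step 7 | 4,5,6-tribromo-3-[2,4,6-tribromo-3-(methylthio)indol-1-yl]indoline-2-thione (racemic) | CSc1c(Br)n(C2C(=S)Nc3cc(Br)c(Br)c(Br)c32)c2cc(Br)cc(Br)c12
F6 | step 3 | 2-[4,6-dibromo-3-(methylthio)indol-1-yl]ethanol | CSc1cn(CCO)c2cc(Br)cc(Br)c12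
F7 | step 3 | 2-[2,4,6-tribromo-3-(methylthio)indol-1-yl]ethanol | CSc1c(Br)n(CCO)c2cc(Br)cc(Br)c12
A1 | alternative 1 | 3-amino-4,5,6-tribromo-2-(methylthio)-1H-indole | CSc1[nH]c2cc(Br)c(Br)c(Br)c2c1N
A2 | alternative 1 | 2-(2-fluoro-5-nitrophenyl)-2-(methylthio)acetaldehyde (racemic) | CSC(C=O)c1cc(ccc1F)[N+](=O)[O-]
A3 | alternative 1 | 4,5,6-tribromo-2-(methylthio)-3-[3-(methylthio)-5-nitroindol-1-yl]-1H-indole | CSc1[nH]c2cc(Br)c(Br)c(Br)c2c1-n1cc(SC)c2cc(ccc21)[N+](=O)[O-]
A4 | alternative 2 | N-(1-acetyl-4,5,6-tribromoindol-3-yl)-3,5-dibromo-2-(2,2-dibromovinyl)aniline | CC(=O)n1cc(Nc2cc(Br)cc(Br)c2C=C(Br)Br)c2c(Br)c(Br)c(Br)cc21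
A5 | alternative 2 | 1-acetyl-4,5,6-tribromo-3-(2,4,6-tribromoindol-1-yl)indole | CC(=O)n1cc(-n2c(Br)cc3c(Br)cc(Br)cc32)c2c(Br)c(Br)c(Br)cc21
A6 | alternative 3 | 4,6-dibromo-1H-indole | Brc1cc(Br)c2cc[nH]c2c1
A7 | alternative 3 | 2-[2,4,6-tribromo-3-(methylthio)indol-1-yl]acetaldehyde (3,4,5-tribromophenyl)hydrazone (identical with 14) | CSc1c(Br)n(C/C=N/Nc2cc(Br)c(Br)c(Br)c2)c2cc(Br)cc(Br)c12
A8 | alternative 3 | 4,5,6-tribromo-3-[2,4,6-tribromo-3-(methylthio)indol-1-yl]-1H-indole (identical with 15) | CSc1c(Br)n(-c2c[nH]c3cc(Br)c(Br)c(Br)c23)c2cc(Br)cc(Br)c12
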